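In a one-step world the product would curve from the first minute, yet the summer run climbs straight and then breaks, as if a solid fed a small dissolved pool that the enzyme drains.

- summer: solid substrate 27 mM; enzyme 18 µM; the very flask that is asked about, followed so far
- flask: solid substrate 27 mM; enzyme 18 µM

summer run (percent of the solid substrate charged)

| time / min | product / % |
|---|---|
| 5.00 | 16.2 |
| 15.0 | 58.0 |
| 25.0 | 95.9 |
| 40.0 | 99.3 |
| 50.0 | 99.9 |

(standard deviation of a reading: 0.5 percentage points)

- solid substrate is a solid; its amount is given per volume of the solution
- at the start none of the solid substrate is in solution
- what has only dissolved of solid substrate counts as not reacted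
- no earlier run changes the charge of enzyme; that part of a forecast is a guess

- apparent order in enzyme when 20 % of the solid substrate are converted (what has only dissolved counts as not reacted) (percent change of the rate of making product for one percent more enzyme charged)

Between 5.00 min and 15.0 min the summer run makes product at a steady rate, per minute, as a share of the charge:

s = 0.0418 min⁻¹

While the pool stands still, dissolving runs at this rate too. I place the reading at 25.0 min about one drain time past the break, which gives the pool:

[S] = 11.1 %

Suppose dissolving slows in proportion as the pool fills, and the drain follows the pool. Then the order in enzyme equals the slowdown of dissolving, the fraction by which dissolving has fallen from its starting rate. There are two ways to reach it.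

The lag way takes the time L by which the straight line misses the origin, and reads 1/L as the sum of the dissolving and drain constants:

L = 1.12 min, order = 1 − L·s/[S] = 0.578

The balance way says that by 5.00 min the solid has given up the product plus a pool already standing at the same [S], and takes that mean rate as the starting rate:

d = ([P] + [S])/t = 0.0547 min⁻¹, slowdown = 1 − s/d = 0.236

The lag way gives more than the balance. Both ways rest on the same [S], read late in the run, so their parting tests nothing about it. The lag way divides by [S] outright, whereas the balance adds it to a larger [P], so the balance leans on [S] less, and I commit to 0.236 as an estimate.

The forecast stood at 0.6, with a range of 0.35 to 0.85, and warned that "the lag is poorly defined".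

The simulation of the flask gives 0.19.

    starting material + enzyme → product + enzyme, rate k1*[starting material]*[enzyme]/(1 + ([starting material]/Km1) + ([product]/Kp1)) (8.74 mM, 21.6 mM, k = 966 M⁻¹ s⁻¹)
    enzyme ⇌ dormant form (K = 0.220, k = 7.66 × 10⁻⁴ s⁻¹)
    solid substrate ⇌ starting material, rate k3*(cs3 - [starting material]) while solid is left; crystals form when [starting material] > cs3 (solubility = 22.0 mM, k = 0.00103 s⁻¹)

In this flask solid substrate enters an empty solution at 0.0504 min⁻¹ of the charge, less than the 0.0547 min⁻¹ reckoned from the balance, and the steady 0.0418 min⁻¹ from the readings then makes the slowdown 0.171 against the 0.236 reckoned before. At 0.300 h the flask holds 10.7 % of the charge as starting material, far less than the saturation level of 81.5 %, with 17.8 % still solid.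

The earlier runs and the new flask were computed with constants of no real substance; noise was put on by code.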